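**Retrosynthetic overview**

1. The target comes from global O-debenzylation of the tetra-O-benzyl flavonolignan 13.
2. 13 comes from a proposed new Ru-catalysed dynamic kinetic resolution–asymmetric transfer hydrogenation (DKR-ATH) of the racemic α-aryloxy-β-benzyloxy propiophenone 11. This sets C7'' and C8'' together as the threo (7''S,8''S) pair.
3. 11 comes from Adler–Lundquist hydroxymethylation and O-benzylation of aryloxy ketone 8. 8 comes from O-alkylation of 5,7-di-O-benzyltricin (6) with phenacyl bromide 7.
4. Ring order: the A ring (from phloroacetophenone) and the B ring (from syringaldehyde) are bought. The C ring is closed by Claisen–Schmidt condensation and I2/DMSO oxidative cyclization to give 6. The side-chain ether and both stereocentres come last.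

Assumptions:
- "Threo" means syn in the zigzag Ar–C7–C8–C9 sense. I checked that the (7''S,8''S) SMILES has this relationship.
- Phenacyl bromide 7 and the Ru catalyst 12 are treated as commercially available.

---

**Step 1**
Reactants: 1 (2',4',6'-trihydroxyacetophenone); 2 (benzyl bromide)
Product: 3 (4',6'-bis(benzyloxy)-2'-hydroxyacetophenone)
Conditions: 2 (2.1 equiv), K2CO3, acetone, reflux
Reagents that add atoms: benzyl bromide, BrCc1ccccc1
Why: Williamson etherification; the 2'-OH is H-bonded to the carbonyl and stays free, while the 4'- and 6'-OH are benzylated.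

**Step 2**
Reactants: 3; 4 (syringaldehyde)
Product: 5 ((E)-2'-hydroxy-4',6'-bis(benzyloxy)-4-hydroxy-3,5-dimethoxychalcone)
Conditions: KOH (4 equiv), EtOH/H2O, rt, 48 h
Reagents that add atoms: none
Why: Claisen–Schmidt condensation; excess base deprotonates the syringyl phenol and aldol dehydration gives the E-enone.

**Step 3**
Reactants: 5
Product: 6 (5,7-di-O-benzyltricin)
Conditions: I2 (0.2 equiv), DMSO, 130 °C
Reagents that add atoms: none
Why: I2/DMSO oxidative cyclization of the 2'-hydroxychalcone (oxa-Michael addition to the flavanone, then iodination/elimination) gives the flavone. Both B-ring positions ortho to the OH are blocked by OMe, so ring iodination is not expected there.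

**Step 4**
Reactants: 6; 7 (2-bromo-1-[4-(benzyloxy)phenyl]ethan-1-one)
Product: 8 (aryloxy ketone)
Conditions: K2CO3, DMF, 50 °C
Reagents that add atoms: none
Why: SN2 of the acidic flavone 4'-phenoxide on the α-bromo ketone, the standard route to β-O-4 ketone models, including with 2,6-dimethoxyphenoxides.

**Step 5**
Reactants: 8; 9 (formaldehyde)
Product: 10 (racemic α-aryloxy-β-hydroxy ketone)
Conditions: HCHO (37% aq., 1.3 equiv), K2CO3 (0.2 equiv), THF/H2O, rt
Reagents that add atoms: formaldehyde, C=O
Why: Adler–Lundquist base-catalysed aldol hydroxymethylation at the activated α-CH2 (α-aryloxy ketone). The new α-centre is racemic and is converted stereoselectively in Step 7.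

**Step 6**
Reactants: 10; 2 (benzyl bromide)
Product: 11 (racemic β-benzyloxy ketone)
Conditions: 2 (3 equiv), Ag2O, CH2Cl2, rt, dark
Reagents that add atoms: benzyl bromide, BrCc1ccccc1
Why: Mild, near-neutral Ag2O-mediated benzylation of the primary alcohol avoids retro-aldol and elimination. The benzyl group is removed together with the others at the end.

**Step 7**
Reactants: 11; 12 (RuCl[(R,R)-TsDPEN](p-cymene), commercial catalyst)
Product: 13 ((7''S,8''S)-tetra-O-benzyl flavonolignan)
Conditions: 12 (3 mol%), HCO2H/Et3N (5:2), CH2Cl2, 40 °C, 36 h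
Reagents that add atoms: none (HCO2H supplies only hydrogen)
Why: Proposed new method: DKR-ATH of a lignin-type α-aryloxy-β-alkoxy aryl ketone, closest known reaction type being Noyori–Ikariya DKR-ATH of α-alkoxy/α-aryloxy β-ketoesters.
- Et3N epimerizes the acidic C8–H of 11 through the enol faster than the slower-reacting enantiomer is reduced.
- The (R,R)-Ru–H transfers hydride through the six-membered outer-sphere TS.
- The CH/π contact between the p-cymene ligand and the p-benzyloxyphenyl ring fixes the carbonyl face. The (R,R) catalyst gives the R-alcohol for a simple aryl alkyl ketone. Here the alkyl carbon C8 outranks the aryl group, so the same spatial outcome is labelled 7''S.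
- The N–H···O(aryl ether) contact selects the matched C8 epimer, giving the syn/threo (8''S) product.
- The flavone C2=C3/C4=O vinylogous ester is not reduced under these conditions.

**Step 8**
Reactants: 13
Product: 14 (target)
Conditions: H2 (1 atm), 10% Pd/C, EtOAc/MeOH 1:1, rt, 2–4 h (monitor)
Reagents that add atoms: none (H2 adds only hydrogen)
Why: Neutral hydrogenolysis removes the 5-, 7-, 4''- and 9''-O-benzyl groups without acid, so the acid-labile p-hydroxybenzylic alcohol survives. C7'' and C8'' are untouched because no bond to a stereocentre is cleaved.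

---

**Compound list**

1 | 2',4',6'-Trihydroxyacetophenone | CC(=O)c1c(O)cc(O)cc1O | starting material
2 | Benzyl bromide | BrCc1ccccc1 | starting material
3 | 4',6'-Bis(benzyloxy)-2'-hydroxyacetophenone | CC(=O)c1c(O)cc(OCc2ccccc2)cc1OCc1ccccc1 | intermediate
4 | Syringaldehyde | COc1cc(C=O)cc(OC)c1O | starting material
5 | (E)-2'-Hydroxy-4',6'-bis(benzyloxy)-4-hydroxy-3,5-dimethoxychalcone | COc1cc(/C=C/C(=O)c2c(O)cc(OCc3ccccc3)cc2OCc2ccccc2)cc(OC)c1O | intermediate
6 | 5,7-Di-O-benzyltricin | COc1cc(-c2cc(=O)c3c(OCc4ccccc4)cc(OCc4ccccc4)cc3o2)cc(OC)c1O | intermediate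
7 | 2-Bromo-1-[4-(benzyloxy)phenyl]ethanone | O=C(CBr)c1ccc(OCc2ccccc2)cc1 | starting material
8 | Aryloxy ketone | COc1cc(-c2cc(=O)c3c(OCc4ccccc4)cc(OCc4ccccc4)cc3o2)cc(OC)c1OCC(=O)c1ccc(OCc2ccccc2)cc1 | intermediate
9 | Formaldehyde | C=O | starting material
10 | Racemic α-aryloxy-β-hydroxy ketone | COc1cc(-c2cc(=O)c3c(OCc4ccccc4)cc(OCc4ccccc4)cc3o2)cc(OC)c1OC(CO)C(=O)c1ccc(OCc2ccccc2)cc1 | intermediate
11 | Racemic β-benzyloxy ketone | COc1cc(-c2cc(=O)c3c(OCc4ccccc4)cc(OCc4ccccc4)cc3o2)cc(OC)c1OC(COCc1ccccc1)C(=O)c1ccc(OCc2ccccc2)cc1 | intermediate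
12 | RuCl[(R,R)-TsDPEN](p-cymene), commercial Ru catalyst (components shown) | Cc1ccc(cc1)S(=O)(=O)N[C@H](c1ccccc1)[C@H](N)c1ccccc1.Cc1ccc(C(C)C)cc1.Cl[Ru] | starting material
13 | (7''S,8''S)-Tetra-O-benzyl flavonolignan | COc1cc(-c2cc(=O)c3c(OCc4ccccc4)cc(OCc4ccccc4)cc3o2)cc(OC)c1O[C@@H](COCc1ccccc1)[C@@H](O)c1ccc(OCc2ccccc2)cc1 | intermediate
14 | (−)-(7''S,8''S)-Tricin 4'-O-[β-(4-hydroxyphenyl)glyceryl] ether | COc1cc(-c2cc(=O)c3c(O)cc(O)cc3o2)cc(OC)c1O[C@@H](CO)[C@@H](O)c1ccc(O)cc1 | target

**Step count:** 8 steps in total.
**Longest linear sequence:** 8 steps (1 → 3 → 5 → 6 → 8 → 10 → 11 → 13 → 14).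

**Three steps most likely to fail**
1. **Step 7 (proposed new DKR-ATH).** Risks are low dr or ee, β-elimination of BnOH to the enone, and too slow a racemization of the α-centre.
   - Fallback: reduce 11 with NaBH4 or Zn(BH4)2, separate the threo diastereomer by chromatography, and resolve its enantiomers by preparative chiral-phase HPLC. Use the (7''S,8''S) enantiomer in Step 8.
2. **Step 5 (hydroxymethylation).** Risks are bis-hydroxymethylation, retro-aldol, and hydroxide attack on the flavone.
   - Fallback: skip 10 and make 11 directly. Alkylate the 4'-phenoxide 6 with racemic α-bromo-β-benzyloxy ketone. Prepare that bromide from 4'-benzyloxyacetophenone by LDA/BnOCH2Cl, then CuBr2.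
3. **Step 8 (global hydrogenolysis).** Risks are C7''–O hydrogenolysis of the p-hydroxybenzylic alcohol and over-reduction of the flavone C2=C3.
   - Fallback: non-reductive debenzylation of 13 with BCl3 and pentamethylbenzene in CH2Cl2 at −78 °C, then a NaHCO3/MeOH quench.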